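The target's only heteroatom goes in late: the primary allylic C–O bond is made by E-selective allylic C–H hydroxylation of the unprotected prenyl terminus of a tricyclic diketone (key step); the two exocyclic methylenes then come from the two ketones.
The diketone (seven-membered rings B and C with the bridgehead alkene) is cut at two C–C bonds to a monocyclic α-chloroketone: type 2 intramolecular oxyallyl cation–diene (4+3) cycloaddition, tether on C2 of the diene.
The cis-2,3-disubstituted cyclohexanone comes from a 2,4-disubstituted cyclohexenone (Mukaiyama–Michael addition of a chloroacetone enol silane, kinetic protonation); the enone comes from (S)-citronellal and a dienyl vinyl ketone by organocatalytic Robinson annulation.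
The vinyl ketone comes from chloroprene, 1-bromo-3-chloropropane and an acrylic Weinreb amide.
Ring order: ring A first, then rings B and C together in one step.

Assumption: the ring double bond of the target (no descriptor in the SMILES) is the only one the bicycle allows, cis within ring C; tricyclic compounds are numbered as tricyclo[8.4.1.0^{2,7}]pentadecanes (C1 bridgehead CH, C2/C7 ring fusion, C3 side-chain carbon, C6 and C14 the carbonyl/methylidene carbons, C10=C11 the bridgehead alkene, C15 the one-carbon bridge).

Step 1
Reactants: 1 2-chlorobuta-1,3-diene (chloroprene); 2 1-bromo-3-chloropropane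
Product: 4 6-chloro-3-methylidenehex-1-ene, via buta-1,3-dien-2-ylmagnesium chloride 3 (not isolated)
Conditions: Mg, ZnCl2 (cat.), THF, reflux; then 2, Li2CuCl4 (3 mol%), THF, 0 °C
Reagents that add atoms: none
Why: Grignard formation from the vinylic chloride followed by a Kochi-type copper-catalysed sp2–sp3 cross-coupling that takes place at the C–Br bond and leaves the C–Cl bond for step 2; no stereocentre is formed.

Step 2
Reactants: 4 6-chloro-3-methylidenehex-1-ene; 5 N-methoxy-N-methylprop-2-enamide
Product: 7 7-methylidenenona-1,8-dien-3-one, via (4-methylidenehex-5-en-1-yl)magnesium chloride 6 (not isolated)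
Conditions: Mg, I2 (cat.), THF, 50 °C; then 5, THF, −78 to 0 °C; poured into cold 1 M HCl
Reagents that add atoms: none
Why: Weinreb ketone synthesis, in which the alkylmagnesium chloride adds once to the amide because the magnesium chelate survives until the cold acidic quench, which also stops the freed amine from adding to the vinyl ketone; no stereocentre is formed.

Step 3
Reactants: 8 (S)-citronellal; 7 7-methylidenenona-1,8-dien-3-one
Product: 10 (4S)-2-(3-methylidenepent-4-en-1-yl)-4-[(2S)-6-methylhept-5-en-2-yl]cyclohex-2-en-1-one, via Michael adduct 9 (not isolated)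
Conditions: (S)-2-[diphenyl(trimethylsilyloxy)methyl]pyrrolidine (10 mol%), ethyl 3,4-dihydroxybenzoate (20 mol%), neat, 4 °C; then KOH, n-Bu4NOH (cat.), THF/Et2O/H2O, 40 °C
Reagents that add atoms: none
Why: Organocatalytic Robinson annulation, in which the E-enamine of 8 adds to the vinyl ketone on the face away from the diarylmethyl group (this sets C4 as S under catalyst control, the side-chain centre coming from 8) and base then closes ring A by aldol condensation through the only ketone enolate that can form a six-membered ring.

Step 4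
Reactants: 11 1-chloropropan-2-one (chloroacetone)
Product: 12 (Z)-[(1-chloroprop-1-en-2-yl)oxy]trimethylsilane
Conditions: TMSOTf, Et3N, Et2O, 0 °C
Reagents that add atoms: trimethylsilyl trifluoromethanesulfonate, C[Si](C)(C)OS(=O)(=O)C(F)(F)F
Why: Soft enolisation and O-silylation toward the more acidic chlorine-bearing carbon gives the chloro enol silane (Z major, the geometry having no bearing on later steps).

Step 5
Reactants: 10 (4S)-2-(3-methylidenepent-4-en-1-yl)-4-[(2S)-6-methylhept-5-en-2-yl]cyclohex-2-en-1-one; 12 (Z)-[(1-chloroprop-1-en-2-yl)oxy]trimethylsilane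
Product: 14 (2S,3S,4S)-3-(1-chloro-2-oxopropyl)-2-(3-methylidenepent-4-en-1-yl)-4-[(2S)-6-methylhept-5-en-2-yl]cyclohexan-1-one, via ring silyl enol ether 13 (not isolated)
Conditions: 12 (1.5 equiv), Tf2NH (5 mol%), CH2Cl2, −78 °C; then HF·pyridine, THF, −78 to −40 °C
Reagents that add atoms: none
Why: Mukaiyama–Michael addition under silyl triflimide catalysis, in which the enol silane attacks C3 of the silyl-activated enone on the face opposite the C4 side chain (3,4-trans) and hands its silyl group to the ring enolate, after which cold protodesilylation of the tetrasubstituted enol ether 13 puts the proton on C2 on the face away from the new C3 substituent and gives the kinetic 2,3-cis ketone, which is kept away from base (the CHCl centre is a mixture and is lost in step 6).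

Step 6
Reactants: 14 (2S,3S,4S)-3-(1-chloro-2-oxopropyl)-2-(3-methylidenepent-4-en-1-yl)-4-[(2S)-6-methylhept-5-en-2-yl]cyclohexan-1-one
Product: 16 (1S,2S,3S,7S)-3-[(2S)-6-methylhept-5-en-2-yl]tricyclo[8.4.1.0^{2,7}]pentadec-10-ene-6,14-dione, via oxyallyl cation 15 (not isolated)
Conditions: Na2CO3, (CF3)2CHOH, 0.005 M, 0 °C to rt
Reagents that add atoms: none
Why: Proposed new method: carbonate in the strongly ionising, weakly nucleophilic fluoroalcohol enolises the methyl ketone toward its methyl group and the secondary chloride leaves to give the W-shaped oxyallyl cation 15, whose substituted terminus is tethered by four atoms to C2 of the butadiene, so a (4+3) cycloaddition across the diene termini closes rings B and C together and leaves the central diene bond as the bridgehead alkene, while the ring A chair (side chain and oxyallyl arm equatorial, dienyl arm axial) lets the diene reach only one face of the cation and so sets C1 as S with C14 trans to C3 across ring B; the closest known reactions are the Föhlisch-type intramolecular oxyallyl cation–diene (4+3) cycloaddition with the tether on a diene terminus and the type 2 intramolecular Diels–Alder reaction of 2-tethered dienes.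

Step 7
Reactants: 16 (1S,2S,3S,7S)-3-[(2S)-6-methylhept-5-en-2-yl]tricyclo[8.4.1.0^{2,7}]pentadec-10-ene-6,14-dione
Product: 17 (1S,2S,3S,7S)-3-[(2S,5E)-7-hydroxy-6-methylhept-5-en-2-yl]tricyclo[8.4.1.0^{2,7}]pentadec-10-ene-6,14-dione
Conditions: SeO2 (0.3 equiv), t-BuOOH (3 equiv), salicylic acid (0.1 equiv), CH2Cl2, 0 °C to rt
Reagents that add atoms: selenium dioxide, O=[Se]=O (delivers the oxygen); tert-butyl hydroperoxide, CC(C)(C)OO (terminal oxidant)
Why: Selenium dioxide allylic oxidation (ene reaction, then 2,3-sigmatropic shift) hydroxylates the E-methyl group of the gem-dimethyl alkene, the most accessible trisubstituted alkene, while the bridgehead alkene is shielded by the bicycle, so the C–O bond forms with E geometry and without protecting groups.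

Step 8
Reactants: 17 (1S,2S,3S,7S)-3-[(2S,5E)-7-hydroxy-6-methylhept-5-en-2-yl]tricyclo[8.4.1.0^{2,7}]pentadec-10-ene-6,14-dione
Product: 18 (2E,6S)-6-[(1S,2S,3S,7S)-6,14-dimethylidenetricyclo[8.4.1.0^{2,7}]pentadec-10-en-3-yl]-2-methylhept-2-en-1-ol
Conditions: Zn, CH2Br2, TiCl4, THF (reagent aged at 5 °C); then 17, CH2Cl2, 0 °C to rt
Reagents that add atoms: dibromomethane, BrCBr
Why: Lombardo (Takai-type) methylenation turns both ketones into 1,1-disubstituted alkenes under non-basic conditions, so the epimerisable ring-fusion carbon C7 next to the ring A ketone keeps its configuration and the free alcohol is tolerated.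

Compound list
1 | 2-chlorobuta-1,3-diene (chloroprene) | C=CC(Cl)=C | starting material
2 | 1-bromo-3-chloropropane | ClCCCBr | starting material
3 | buta-1,3-dien-2-ylmagnesium chloride | C=CC(=C)[Mg]Cl | intermediate (not isolated)
4 | 6-chloro-3-methylidenehex-1-ene | ClCCCC(=C)C=C | intermediate
5 | N-methoxy-N-methylprop-2-enamide | C=CC(=O)N(C)OC | starting material
6 | (4-methylidenehex-5-en-1-yl)magnesium chloride | Cl[Mg]CCCC(=C)C=C | intermediate (not isolated)
7 | 7-methylidenenona-1,8-dien-3-one | C=CC(=O)CCCC(=C)C=C | intermediate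
8 | (S)-citronellal, (3S)-3,7-dimethyloct-6-enal | C[C@@H](CCC=C(C)C)CC=O | starting material
9 | (2S)-9-methylidene-2-[(2S)-6-methylhept-5-en-2-yl]-5-oxoundec-10-enal (Michael adduct) | O=C[C@H]([C@@H](C)CCC=C(C)C)CCC(=O)CCCC(=C)C=C | intermediate (not isolated)
10 | (4S)-2-(3-methylidenepent-4-en-1-yl)-4-[(2S)-6-methylhept-5-en-2-yl]cyclohex-2-en-1-one | O=C1CC[C@@H]([C@@H](C)CCC=C(C)C)C=C1CCC(=C)C=C | intermediate
11 | 1-chloropropan-2-one (chloroacetone) | CC(=O)CCl | starting material
12 | (Z)-[(1-chloroprop-1-en-2-yl)oxy]trimethylsilane | Cl/C=C(/C)O[Si](C)(C)C | intermediate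
13 | {[(3S,4S)-3-(1-chloro-2-oxopropyl)-2-(3-methylidenepent-4-en-1-yl)-4-[(2S)-6-methylhept-5-en-2-yl]cyclohex-1-en-1-yl]oxy}trimethylsilane (ring silyl enol ether, both CHCl epimers) | C[Si](C)(C)OC=1CC[C@@H]([C@@H](C)CCC=C(C)C)[C@H](C(Cl)C(C)=O)C=1CCC(=C)C=C | intermediate (not isolated)
14 | (2S,3S,4S)-3-(1-chloro-2-oxopropyl)-2-(3-methylidenepent-4-en-1-yl)-4-[(2S)-6-methylhept-5-en-2-yl]cyclohexan-1-one (2,3-cis, 3,4-trans, both CHCl epimers) | O=C1CC[C@@H]([C@@H](C)CCC=C(C)C)[C@H](C(Cl)C(C)=O)[C@@H]1CCC(=C)C=C | intermediate
15 | oxyallyl cation (zwitterion) formed from 14 by loss of HCl, ring stereocentres as in 14 | O=C1CC[C@@H]([C@@H](C)CCC=C(C)C)[C@H]([CH+]C([O-])=C)[C@@H]1CCC(=C)C=C | intermediate (not isolated)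
16 | (1S,2S,3S,7S)-3-[(2S)-6-methylhept-5-en-2-yl]tricyclo[8.4.1.0^{2,7}]pentadec-10-ene-6,14-dione | O=C1CC[C@@H]([C@@H](C)CCC=C(C)C)[C@H]2[C@@H]1CCC1=CCCC(=O)[C@H]2C1 | intermediate
17 | (1S,2S,3S,7S)-3-[(2S,5E)-7-hydroxy-6-methylhept-5-en-2-yl]tricyclo[8.4.1.0^{2,7}]pentadec-10-ene-6,14-dione | O=C1CC[C@@H]([C@@H](C)CC/C=C(\C)CO)[C@H]2[C@@H]1CCC1=CCCC(=O)[C@H]2C1 | intermediate
18 | (2E,6S)-6-[(1S,2S,3S,7S)-6,14-dimethylidenetricyclo[8.4.1.0^{2,7}]pentadec-10-en-3-yl]-2-methylhept-2-en-1-ol | C=C1CC[C@@H]([C@@H](C)CC/C=C(\C)CO)[C@H]2[C@@H]1CCC1=CCCC(=C)[C@H]2C1 | target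

Total step count: 8. Longest linear sequence: 7 steps (1, 2, 3, 5, 6, 7, 8, from chloroprene); 5 steps from (S)-citronellal.

Three steps most likely to fail

Step 6 (the proposed new cycloaddition). Ring B must close through a seven-membered tether before the oxyallyl cation is lost to solvent capture, Favorskii contraction or attack by the ring A enolate, and the facial selectivity at C1 rests on a conformational argument only. The fallback uses known chemistry, sets out from enone 10 and comes back at diketone 16. The open-chain diene of 10 is first turned into a seven-membered ketone by the intermolecular Noyori (4+3) cycloaddition with 1,1,3,3-tetrabromoacetone and Fe2(CO)9 (benzene, 60 °C), which gives the dibromocycloheptenone enone F1. Zn–Cu couple with NH4Cl in MeOH removes both bromines and gives the cycloheptenone enone F2. TMSOTf and Et3N then give the cycloheptadienyl silyl enol ether F3 (the regioisomeric enol ether is hydrolysed back to F2 and recycled). TiCl4 in CH2Cl2 at −78 °C closes ring B by intramolecular Mukaiyama–Michael addition to the cyclohexenone, anti to the side chain, and cold protonation of the ring A enolate from the face away from the new bridge gives 16. This costs two more steps, and the configuration at C1 is less secure than in step 6.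

Step 5. The chlorinated enol silane is a weak nucleophile for a 2,4-disubstituted enone, and the protonation may give some 2,3-trans ketone, which would lead to the wrong ring fusion. The fallback sets out from 10 and comes back at 16. Enone 10 is treated with the more nucleophilic, commercial 2-(trimethylsilyloxy)propene under the same Tf2NH catalysis, which gives the acetonyl ring silyl enol ether F4. With the ring ketone masked, LDA (THF, −78 °C) removes a proton from the methyl group of the side-chain ketone and N-chlorosuccinimide gives the chloromethyl ketone silyl enol ether F5. HF·pyridine at −78 °C then unmasks the ring ketone with kinetic protonation and gives the cis chloromethyl ketone F6. Under the conditions of step 6, F6 ionises to the same oxyallyl cation 15 and so gives 16. This addresses the reactivity problem only; the cis selectivity still rests on kinetic protonation.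

Step 7. The bridgehead alkene or the ketone α-positions may also be oxidised, and part of the product may go on to the enal. The fallback sets out from 16 and comes back at 17. Cross-metathesis of the prenyl terminus of 16 with methacrolein (second-generation Hoveyda–Grubbs catalyst, CH2Cl2, 40 °C; the hindered bridgehead alkene does not take part) gives the E-enal diketone F7. NaBH(OAc)3 reduces the aldehyde but not the two ketones and gives 17; the oxygen then comes from methacrolein instead of a C–H oxidation.

Further compounds
F1 | step 6 | (4S)-2-[2-(4,6-dibromo-5-oxocyclohept-1-en-1-yl)ethyl]-4-[(2S)-6-methylhept-5-en-2-yl]cyclohex-2-en-1-one (bromide epimers) | O=C1CC[C@@H]([C@@H](C)CCC=C(C)C)C=C1CCC1=CCC(Br)C(=O)C(Br)C1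
F2 | step 6 | (4S)-4-[(2S)-6-methylhept-5-en-2-yl]-2-[2-(5-oxocyclohept-1-en-1-yl)ethyl]cyclohex-2-en-1-one | O=C1CC[C@@H]([C@@H](C)CCC=C(C)C)C=C1CCC1=CCCC(=O)CC1
F3 | step 6 | (4S)-4-[(2S)-6-methylhept-5-en-2-yl]-2-{2-[5-(trimethylsilyloxy)cyclohepta-1,5-dien-1-yl]ethyl}cyclohex-2-en-1-one | O=C1CC[C@@H]([C@@H](C)CCC=C(C)C)C=C1CCC1=CCCC(O[Si](C)(C)C)=CC1
F4 | step 5 | 1-[(1S,6S)-2-(3-methylidenepent-4-en-1-yl)-6-[(2S)-6-methylhept-5-en-2-yl]-3-(trimethylsilyloxy)cyclohex-2-en-1-yl]propan-2-one | C[Si](C)(C)OC=1CC[C@@H]([C@@H](C)CCC=C(C)C)[C@H](CC(C)=O)C=1CCC(=C)C=C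
F5 | step 5 | 1-chloro-3-[(1S,6S)-2-(3-methylidenepent-4-en-1-yl)-6-[(2S)-6-methylhept-5-en-2-yl]-3-(trimethylsilyloxy)cyclohex-2-en-1-yl]propan-2-one | C[Si](C)(C)OC=1CC[C@@H]([C@@H](C)CCC=C(C)C)[C@H](CC(=O)CCl)C=1CCC(=C)C=C
F6 | step 5 | (2S,3S,4S)-3-(3-chloro-2-oxopropyl)-2-(3-methylidenepent-4-en-1-yl)-4-[(2S)-6-methylhept-5-en-2-yl]cyclohexan-1-one | O=C1CC[C@@H]([C@@H](C)CCC=C(C)C)[C@H](CC(=O)CCl)[C@@H]1CCC(=C)C=C
F7 | step 7 | (2E,6S)-6-[(1S,2S,3S,7S)-6,14-dioxotricyclo[8.4.1.0^{2,7}]pentadec-10-en-3-yl]-2-methylhept-2-enal | O=C1CC[C@@H]([C@@H](C)CC/C=C(\C)C=O)[C@H]2[C@@H]1CCC1=CCCC(=O)[C@H]2C1
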